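The carbocycle is made by forming the C4a–C5 bond. The key step uses the way the two rings are joined: C4a, next to the pyrone carbonyl C4, carries the secondary alcohol carbon C5, and the mutually trans carbinols C6, C7 and C8 lead on to pyrone carbon C8a. A Nozaki–Hiyama–Kishi addition of a C4a–I bond to a C5 aldehyde therefore closes the six-membered carbocycle and creates the last stereocentre in one operation. The precursor is a 3-iodo-4-pyrone with the protected arylethyl group at C2 and, at C8a, a tri-O-benzyl aldehyde chain whose three stereocentres come unchanged from L-xylose.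

Key step: step 14

Remark: the C6–C8 stereotriad equals L-xylose read from C1 (the same as D-xylose read from C5); L-xylose is used because its anomeric carbon becomes the alkyne directly, so no meso 2,3,4-tri-O-benzylxylitol is passed. Compound 1 is taken as purchased (two routine steps from isovanillin otherwise), and chromone numbering is used for the future ring atoms.

Step 1
Reactants: 1 3-(benzyloxy)-4-methoxybenzyl alcohol
Product: 2 3-(benzyloxy)-4-methoxybenzyl bromide
Conditions: PBr3, CH2Cl2, 0 °C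
Reagents that add atoms: phosphorus tribromide, BrP(Br)Br
Why: Bromination of a benzylic alcohol through its phosphite ester (SN2 by bromide) should be fast at the electron-rich benzylic carbon and leaves the aryl benzyl ether alone.

Step 2
Reactants: 3 methyl acetoacetate; 2 3-(benzyloxy)-4-methoxybenzyl bromide
Product: 5 methyl 5-[3-(benzyloxy)-4-methoxyphenyl]-3-oxopentanoate, via acetoacetate dianion 4 (not isolated)
Conditions: NaH, THF, 0 °C; n-BuLi; then 2, 0 °C to rt; aq. HCl
Reagents that add atoms: none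
Why: Dianion γ-alkylation of a β-keto ester (Weiler alkylation): the more basic terminal carbanion attacks the benzylic bromide and builds the arylethyl ketone chain in one step.

Step 3
Reactants: 5 methyl 5-[3-(benzyloxy)-4-methoxyphenyl]-3-oxopentanoate
Product: 6 methyl {2-[2-(3-(benzyloxy)-4-methoxyphenyl)ethyl]-1,3-dioxolan-2-yl}acetate
Conditions: ethylene glycol, p-TsOH (cat.), toluene, reflux, Dean–Stark
Reagents that add atoms: ethylene glycol, OCCO
Why: Acid-catalysed ketalisation with azeotropic removal of water masks the ketone, so that the future C3 stays a non-nucleophilic CH2 and the keto oxygen cannot close the pyrone before iodine is in place.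

Step 4
Reactants: 6 methyl {2-[2-(3-(benzyloxy)-4-methoxyphenyl)ethyl]-1,3-dioxolan-2-yl}acetate
Product: 7 2-{2-[2-(3-(benzyloxy)-4-methoxyphenyl)ethyl]-1,3-dioxolan-2-yl}-N-methoxy-N-methylacetamide
Conditions: MeNHOMe·HCl, iPrMgCl, THF, −20 °C
Reagents that add atoms: N,O-dimethylhydroxylamine hydrochloride, CNOC.Cl
Why: Aminolysis of the ester by the magnesium amide of N,O-dimethylhydroxylamine (Weinreb amide formation) proceeds under basic conditions that the dioxolane tolerates.

Step 5
Reactants: 8 L-xylose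
Product: 9 methyl L-xylopyranoside (α/β mixture)
Conditions: MeOH, HCl (cat.), reflux
Reagents that add atoms: methanol, CO
Why: Fischer glycosidation under thermodynamic control ties up C1 and O5 in the pyranoside so that only O2, O3 and O4 remain for benzylation, and no stereocentre of the later chain is touched.

Step 6
Reactants: 9 methyl L-xylopyranoside
Product: 10 methyl 2,3,4-tri-O-benzyl-L-xylopyranoside (α/β mixture)
Conditions: BnBr, NaH, DMF, 0 °C to rt
Reagents that add atoms: benzyl bromide, BrCc1ccccc1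
Why: Williamson etherification of the three secondary alkoxides installs the benzyl ethers that stay until the last step.

Step 7
Reactants: 10 methyl 2,3,4-tri-O-benzyl-L-xylopyranoside
Product: 11 2,3,4-tri-O-benzyl-L-xylopyranose (α/β mixture)
Conditions: AcOH, 1 M aq. H2SO4, 90 °C
Reagents that add atoms: water, O
Why: Acid hydrolysis of the glycosidic acetal through the oxocarbenium ion frees the hemiacetal, while benzyl ethers are stable to hot aqueous acid.

Step 8
Reactants: 11 2,3,4-tri-O-benzyl-L-xylopyranose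
Product: 12 (2S,3S,4R)-2,3,4-tris(benzyloxy)hex-5-yn-1-ol
Conditions: dimethyl (1-diazo-2-oxopropyl)phosphonate, K2CO3, MeOH, rt
Reagents that add atoms: dimethyl (1-diazo-2-oxopropyl)phosphonate, CC(=O)C(=[N+]=[N-])P(=O)(OC)OC
Why: Ohira–Bestmann (Seyferth–Gilbert) homologation of the open-chain aldehyde in equilibrium with the lactol turns xylose C1 into the alkyne (future C8a and C4a) and leaves O5 as the only free hydroxyl, which differentiates the two chain ends while the mild carbonate base should leave the α-benzyloxy centre intact.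

Step 9
Reactants: 12 (2S,3S,4R)-2,3,4-tris(benzyloxy)hex-5-yn-1-ol
Product: 13 tert-butyl{[(2S,3S,4R)-2,3,4-tris(benzyloxy)hex-5-yn-1-yl]oxy}dimethylsilane
Conditions: TBSCl, imidazole, CH2Cl2, rt
Reagents that add atoms: tert-butyldimethylsilyl chloride, CC(C)(C)[Si](C)(C)Cl
Why: Silylation of the single primary alcohol keeps the future C5 oxygen inert during acetylide formation and amine addition and is removable by the aqueous acid used later.

Step 10
Reactants: 13 tert-butyl{[(2S,3S,4R)-2,3,4-tris(benzyloxy)hex-5-yn-1-yl]oxy}dimethylsilane; 7 2-{2-[2-(3-(benzyloxy)-4-methoxyphenyl)ethyl]-1,3-dioxolan-2-yl}-N-methoxy-N-methylacetamide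
Product: 15 (5R,6S,7S)-5,6,7-tris(benzyloxy)-1-{2-[2-(3-(benzyloxy)-4-methoxyphenyl)ethyl]-1,3-dioxolan-2-yl}-8-[(tert-butyldimethylsilyl)oxy]oct-3-yn-2-one, via lithium acetylide 14 (not isolated)
Conditions: n-BuLi, THF, −78 °C; then 7, −78 to 0 °C; AcOH
Reagents that add atoms: none
Why: Acylation of a lithium acetylide by a Weinreb amide stops at the ynone because the chelated tetrahedral adduct survives until the acetic acid quench, and the propargylic C8 centre is not deprotonated.

Step 11
Reactants: 15 (5R,6S,7S)-5,6,7-tris(benzyloxy)-1-{2-[2-(3-(benzyloxy)-4-methoxyphenyl)ethyl]-1,3-dioxolan-2-yl}-8-[(tert-butyldimethylsilyl)oxy]oct-3-yn-2-one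
Product: 17 (5R,6S,7S)-5,6,7-tris(benzyloxy)-1-{2-[2-(3-(benzyloxy)-4-methoxyphenyl)ethyl]-1,3-dioxolan-2-yl}-8-[(tert-butyldimethylsilyl)oxy]-3-iodo-4-(morpholin-4-yl)oct-3-en-2-one (C3=C4 geometry not defined), via morpholine enaminone 16 (not isolated)
Conditions: morpholine, THF, rt; then I2, Et3N, 0 °C
Reagents that add atoms: morpholine, C1COCCN1; iodine, II
Why: Aza-Michael addition of the secondary amine to the ynone puts nitrogen on C8a and makes C4a the α-carbon of an enaminone, the one strongly nucleophilic carbon of the molecule, which iodine then substitutes (electrophilic α-iodination of an enaminone) without touching the electron-rich arene or the benzyl ethers.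

Step 12
Reactants: 17 (5R,6S,7S)-5,6,7-tris(benzyloxy)-1-{2-[2-(3-(benzyloxy)-4-methoxyphenyl)ethyl]-1,3-dioxolan-2-yl}-8-[(tert-butyldimethylsilyl)oxy]-3-iodo-4-(morpholin-4-yl)oct-3-en-2-one
Product: 18 2-[(1S,2R,3S)-1,2,3-tris(benzyloxy)-4-hydroxybutyl]-6-[2-(3-(benzyloxy)-4-methoxyphenyl)ethyl]-3-iodo-4H-pyran-4-one
Conditions: 2 M aq. HCl, THF, rt
Reagents that add atoms: water, O
Why: Acid-catalysed ketal hydrolysis unmasks the C2 ketone, whose enol oxygen adds to C8a of the protonated iodo-enaminone and expels morpholine (addition–elimination cyclocondensation, the ring closure by which enaminones give 3-iodochromones), so the 4-pyrone should form with iodine fixed at C4a while the same acid cleaves the primary silyl ether.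

Step 13
Reactants: 18 2-[(1S,2R,3S)-1,2,3-tris(benzyloxy)-4-hydroxybutyl]-6-[2-(3-(benzyloxy)-4-methoxyphenyl)ethyl]-3-iodo-4H-pyran-4-one
Product: 19 (2R,3S,4S)-2,3,4-tris(benzyloxy)-4-{6-[2-(3-(benzyloxy)-4-methoxyphenyl)ethyl]-3-iodo-4-oxo-4H-pyran-2-yl}butanal
Conditions: Dess–Martin periodinane, CH2Cl2, 0 °C to rt
Reagents that add atoms: none
Why: Dess–Martin oxidation converts the primary alcohol into the aldehyde under non-basic conditions that should not epimerise C6 or eliminate benzyl alcohol, and the crude aldehyde is taken on at once.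

Step 14
Reactants: 19 (2R,3S,4S)-2,3,4-tris(benzyloxy)-4-{6-[2-(3-(benzyloxy)-4-methoxyphenyl)ethyl]-3-iodo-4-oxo-4H-pyran-2-yl}butanal
Product: 20 (5S,6S,7R,8S)-6,7,8-tris(benzyloxy)-2-[2-(3-(benzyloxy)-4-methoxyphenyl)ethyl]-5-hydroxy-5,6,7,8-tetrahydro-4H-chromen-4-one
Conditions: CrCl2 (10 equiv), NiCl2 (10 mol%), degassed DMSO (0.005 M), rt; aq. work-up
Reagents that add atoms: none
Why: Proposed new method: CrCl2 reduces NiCl2 to zerovalent nickel, which inserts into the C4a–I bond; the pyranonyl group is handed to trivalent chromium, and the alkenylchromium adds to the tethered C5 aldehyde through a four-centre C–Cr/C=O transition state, the carbocycle closing in a 6-exo-trig mode. The closest known reaction type is the intramolecular Nozaki–Hiyama–Kishi cyclisation of α-iodoenones and other alkenyl iodides onto aldehydes; the 3-iodo-4-pyrone is an α-iodo vinylogous ester of the same polarity but has not served as the halide. C6, C7 and C8 arrive fixed from L-xylose, so C5 is the only new stereocentre, and it is controlled by the ring transition state: the three trans benzyloxy groups sit pseudo-equatorial in the forming half-chair, and the aldehyde oxygen, bound to chromium above the pyrone plane, turns away from the C4 carbonyl (allylic strain) and from the C6–O dipole (Felkin–Anh, no chelate in DMSO), so it should end pseudo-axial and cis to O6, that is 5S. The step needs the C–I bond to react in preference to the pyrone carbonyl and the α,β-dibenzyloxy aldehyde to survive without enolisation or loss of benzyl alcohol; the carbonyl-selective, barely basic organochromium secures both, and high dilution keeps the addition intramolecular.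

Step 15
Reactants: 20 (5S,6S,7R,8S)-6,7,8-tris(benzyloxy)-2-[2-(3-(benzyloxy)-4-methoxyphenyl)ethyl]-5-hydroxy-5,6,7,8-tetrahydro-4H-chromen-4-one
Product: 21 (5S,6S,7R,8S)-5,6,7,8-tetrahydroxy-2-[2-(3-hydroxy-4-methoxyphenyl)ethyl]-5,6,7,8-tetrahydro-4H-chromen-4-one (CNP0224308.1)
Conditions: H2 (1 atm), Pd/C, EtOAc–MeOH, rt
Reagents that add atoms: none
Why: Catalytic hydrogenolysis of the three alkyl benzyl ethers and the aryl benzyl ether should release the tetrol and the phenol without touching any stereocentre, since 4-pyranones normally resist hydrogenation at one atmosphere.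

Compound list
1 | 3-(benzyloxy)-4-methoxybenzyl alcohol | COc1ccc(CO)cc1OCc1ccccc1 | starting material
2 | 3-(benzyloxy)-4-methoxybenzyl bromide | COc1ccc(CBr)cc1OCc1ccccc1 | intermediate
3 | methyl acetoacetate | CC(=O)CC(=O)OC | starting material
4 | sodium lithium dianion of methyl acetoacetate (not isolated) | [Na+].[Li+].COC([O-])=CC([O-])=C | intermediate
5 | methyl 5-[3-(benzyloxy)-4-methoxyphenyl]-3-oxopentanoate | COC(=O)CC(=O)CCc1ccc(OC)c(OCc2ccccc2)c1 | intermediate
6 | methyl {2-[2-(3-(benzyloxy)-4-methoxyphenyl)ethyl]-1,3-dioxolan-2-yl}acetate | COC(=O)CC1(CCc2ccc(OC)c(OCc3ccccc3)c2)OCCO1 | intermediate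
7 | 2-{2-[2-(3-(benzyloxy)-4-methoxyphenyl)ethyl]-1,3-dioxolan-2-yl}-N-methoxy-N-methylacetamide | CON(C)C(=O)CC1(CCc2ccc(OC)c(OCc3ccccc3)c2)OCCO1 | intermediate
8 | L-xylose (open-chain form drawn) | OC[C@H](O)[C@@H](O)[C@H](O)C=O | starting material
9 | methyl L-xylopyranoside (α/β) | COC1OC[C@H](O)[C@@H](O)[C@@H]1O | intermediate
10 | methyl 2,3,4-tri-O-benzyl-L-xylopyranoside (α/β) | COC1OC[C@H](OCc2ccccc2)[C@@H](OCc2ccccc2)[C@@H]1OCc1ccccc1 | intermediate
11 | 2,3,4-tri-O-benzyl-L-xylopyranose (α/β) | OC1OC[C@H](OCc2ccccc2)[C@@H](OCc2ccccc2)[C@@H]1OCc1ccccc1 | intermediate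
12 | (2S,3S,4R)-2,3,4-tris(benzyloxy)hex-5-yn-1-ol | C#C[C@@H](OCc1ccccc1)[C@H](OCc1ccccc1)[C@@H](OCc1ccccc1)CO | intermediate
13 | tert-butyl{[(2S,3S,4R)-2,3,4-tris(benzyloxy)hex-5-yn-1-yl]oxy}dimethylsilane | C#C[C@@H](OCc1ccccc1)[C@H](OCc1ccccc1)[C@@H](OCc1ccccc1)CO[Si](C)(C)C(C)(C)C | intermediate
14 | lithium acetylide of 13, [(3R,4S,5S)-3,4,5-tris(benzyloxy)-6-[(tert-butyldimethylsilyl)oxy]hex-1-yn-1-yl]lithium (not isolated) | [Li]C#C[C@@H](OCc1ccccc1)[C@H](OCc1ccccc1)[C@@H](OCc1ccccc1)CO[Si](C)(C)C(C)(C)C | intermediate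
15 | (5R,6S,7S)-5,6,7-tris(benzyloxy)-1-{2-[2-(3-(benzyloxy)-4-methoxyphenyl)ethyl]-1,3-dioxolan-2-yl}-8-[(tert-butyldimethylsilyl)oxy]oct-3-yn-2-one | COc1ccc(CCC2(CC(=O)C#C[C@@H](OCc3ccccc3)[C@H](OCc3ccccc3)[C@@H](OCc3ccccc3)CO[Si](C)(C)C(C)(C)C)OCCO2)cc1OCc1ccccc1 | intermediate
16 | (5R,6S,7S)-5,6,7-tris(benzyloxy)-1-{2-[2-(3-(benzyloxy)-4-methoxyphenyl)ethyl]-1,3-dioxolan-2-yl}-8-[(tert-butyldimethylsilyl)oxy]-4-(morpholin-4-yl)oct-3-en-2-one (not isolated; C3=C4 geometry not defined) | COc1ccc(CCC2(CC(=O)C=C(N3CCOCC3)[C@@H](OCc3ccccc3)[C@H](OCc3ccccc3)[C@@H](OCc3ccccc3)CO[Si](C)(C)C(C)(C)C)OCCO2)cc1OCc1ccccc1 | intermediate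
17 | (5R,6S,7S)-5,6,7-tris(benzyloxy)-1-{2-[2-(3-(benzyloxy)-4-methoxyphenyl)ethyl]-1,3-dioxolan-2-yl}-8-[(tert-butyldimethylsilyl)oxy]-3-iodo-4-(morpholin-4-yl)oct-3-en-2-one (C3=C4 geometry not defined) | COc1ccc(CCC2(CC(=O)C(I)=C(N3CCOCC3)[C@@H](OCc3ccccc3)[C@H](OCc3ccccc3)[C@@H](OCc3ccccc3)CO[Si](C)(C)C(C)(C)C)OCCO2)cc1OCc1ccccc1 | intermediate
18 | 2-[(1S,2R,3S)-1,2,3-tris(benzyloxy)-4-hydroxybutyl]-6-[2-(3-(benzyloxy)-4-methoxyphenyl)ethyl]-3-iodo-4H-pyran-4-one | COc1ccc(CCc2cc(=O)c(I)c(o2)[C@@H](OCc3ccccc3)[C@H](OCc3ccccc3)[C@@H](OCc3ccccc3)CO)cc1OCc1ccccc1 | intermediate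
19 | (2R,3S,4S)-2,3,4-tris(benzyloxy)-4-{6-[2-(3-(benzyloxy)-4-methoxyphenyl)ethyl]-3-iodo-4-oxo-4H-pyran-2-yl}butanal (precursor of the key step) | COc1ccc(CCc2cc(=O)c(I)c(o2)[C@@H](OCc3ccccc3)[C@H](OCc3ccccc3)[C@@H](OCc3ccccc3)C=O)cc1OCc1ccccc1 | intermediate
20 | (5S,6S,7R,8S)-6,7,8-tris(benzyloxy)-2-[2-(3-(benzyloxy)-4-methoxyphenyl)ethyl]-5-hydroxy-5,6,7,8-tetrahydro-4H-chromen-4-one (product of the key step) | COc1ccc(CCc2cc(=O)c3c(o2)[C@@H](OCc4ccccc4)[C@H](OCc4ccccc4)[C@@H](OCc4ccccc4)[C@H]3O)cc1OCc1ccccc1 | intermediate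
21 | (5S,6S,7R,8S)-5,6,7,8-tetrahydroxy-2-[2-(3-hydroxy-4-methoxyphenyl)ethyl]-5,6,7,8-tetrahydro-4H-chromen-4-one | COc1ccc(CCc2cc(=O)c3c(o2)[C@@H](O)[C@H](O)[C@@H](O)[C@H]3O)cc1O | target

Total step count: 15. Longest linear sequence: 11 steps (L-xylose 8 to target 21, steps 5 to 15).

Steps most likely to fail

Step 14. The iodopyrone may be slow to enter the nickel cycle, the alkenylchromium may be protonated before it reaches the aldehyde (loss of iodine without ring closure), or the two faces of the aldehyde may be attacked with poor selectivity, so that part of the material closes with C5 trans to O6. The fallback makes the same bond by known halogen–magnesium chemistry; it sets out from 19 and comes back at 20. Aldehyde 19 would be oxidised (NaClO2, NaH2PO4, 2-methyl-2-butene, t-BuOH–water; Pinnick oxidation) to (2R,3S,4S)-2,3,4-tris(benzyloxy)-4-{6-[2-(3-(benzyloxy)-4-methoxyphenyl)ethyl]-3-iodo-4-oxo-4H-pyran-2-yl}butanoic acid F1. This would be coupled with N,O-dimethylhydroxylamine (EDC·HCl, i-Pr2NEt, CH2Cl2) to the corresponding N-methoxy-N-methylbutanamide F2. Iodine–magnesium exchange with iPrMgCl·LiCl in THF at −40 °C, an established way to metalate 3-halo-4-pyranone rings for carbonyl addition, would be followed by intramolecular acylation (Parham-type cyclisation) to (6R,7S,8S)-6,7,8-tris(benzyloxy)-2-[2-(3-(benzyloxy)-4-methoxyphenyl)ethyl]-7,8-dihydro-4H-chromene-4,5(6H)-dione F3. The low temperature keeps the metalated pyrone from opening. Reduction of the C5 ketone with LiBH(s-Bu)3 in THF at −78 °C, the bulky hydride entering equatorially, should give the pseudo-axial alcohol cis to O6, which is 20.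

Step 12. The enaminone may hydrolyse to an open iodo-triketone faster than it cyclises, and iodine may then be lost or move to C3. The fallback closes the ring by electrophilic activation instead; it sets out from ynone 15 and comes back at 18. ICl in CH2Cl2 at −78 °C should trigger a 6-endo-dig iodocyclisation in which a dioxolane oxygen attacks C8a while iodine is delivered to C4a, and chloride opens the resulting oxonium ion. This gives 6-[(1S,2R,3S)-1,2,3-tris(benzyloxy)-4-[(tert-butyldimethylsilyl)oxy]butyl]-2-[2-(3-(benzyloxy)-4-methoxyphenyl)ethyl]-2-(2-chloroethoxy)-5-iodo-2,3-dihydro-4H-pyran-4-one F4. Treatment with 2 M aq. HCl in THF would eliminate 2-chloroethanol to the aromatic pyrone and remove the silyl ether, giving 18. This variant is held in reserve because the O6 benzyl ether could compete for the activated alkyne.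

Step 15. Hydrogen may add to the pyrone C2=C3 bond, or the C5–O and C8–O bonds, which are allylic to the pyrone, may be cleaved along with the benzyl ethers. The fallback replaces hydrogenolysis by Lewis-acid dealkylation; it sets out from 20 and arrives directly at 21. BCl3 with pentamethylbenzene as benzyl-cation scavenger in CH2Cl2 at −78 °C would remove all four benzyl groups; it makes no new compound (F0).

Further compounds
F1 | step 14 | (2R,3S,4S)-2,3,4-tris(benzyloxy)-4-{6-[2-(3-(benzyloxy)-4-methoxyphenyl)ethyl]-3-iodo-4-oxo-4H-pyran-2-yl}butanoic acid | COc1ccc(CCc2cc(=O)c(I)c(o2)[C@@H](OCc3ccccc3)[C@H](OCc3ccccc3)[C@@H](OCc3ccccc3)C(=O)O)cc1OCc1ccccc1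
F2 | step 14 | (2R,3S,4S)-2,3,4-tris(benzyloxy)-4-{6-[2-(3-(benzyloxy)-4-methoxyphenyl)ethyl]-3-iodo-4-oxo-4H-pyran-2-yl}-N-methoxy-N-methylbutanamide | COc1ccc(CCc2cc(=O)c(I)c(o2)[C@@H](OCc3ccccc3)[C@H](OCc3ccccc3)[C@@H](OCc3ccccc3)C(=O)N(C)OC)cc1OCc1ccccc1
F3 | step 14 | (6R,7S,8S)-6,7,8-tris(benzyloxy)-2-[2-(3-(benzyloxy)-4-methoxyphenyl)ethyl]-7,8-dihydro-4H-chromene-4,5(6H)-dione | COc1ccc(CCc2cc(=O)c3c(o2)[C@@H](OCc4ccccc4)[C@H](OCc4ccccc4)[C@@H](OCc4ccccc4)C3=O)cc1OCc1ccccc1
F4 | step 12 | 6-[(1S,2R,3S)-1,2,3-tris(benzyloxy)-4-[(tert-butyldimethylsilyl)oxy]butyl]-2-[2-(3-(benzyloxy)-4-methoxyphenyl)ethyl]-2-(2-chloroethoxy)-5-iodo-2,3-dihydro-4H-pyran-4-one (C2 epimers) | COc1ccc(CCC2(OCCCl)CC(=O)C(I)=C(O2)[C@@H](OCc3ccccc3)[C@H](OCc3ccccc3)[C@@H](OCc3ccccc3)CO[Si](C)(C)C(C)(C)C)cc1OCc1ccccc1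
F0 | step 15 | none | none
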